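Retrosynthetic overview (daucane numbering: C1 quaternary carbon, C4=C5 and C8=C9 alkenes, C14 the CH2O carbon)
- The target comes from unprotected vanillic acid and dauca-4,8-dien-14-ol by Mitsunobu esterification; the alcohol comes from daucenal by 1,2-reduction.
- Ring B (seven-membered) is formed last. C8=C9 is closed by intramolecular aldol condensation of a dialdehyde. Its C5–C6 arm comes from a Negishi coupling on a cyclopentenyl triflate, which also fixes C4=C5.
- Ring A (five-membered) is formed first, in the key step. The ring-fusion bond C1–C5 is made by an asymmetric carbene-catalysed Stetter cyclisation, in which the formyl carbon acts as an acyl anion and attacks the β-carbon of a β-methyl enoate. Both carbons are natively electrophilic, and this step sets the only stereocentre.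
- The acyclic aldehyde is made in one operation from methyl geranate and CO by hydroboration–carbonylation.

Step 2 is written for the enantiomer of the triazolium salt that, on this new substrate, directs attack to the Re face of C3. Both antipodes of the salt are commercial.

Step 1
Reactants: 1 methyl (2E)-3,7-dimethylocta-2,6-dienoate (methyl geranate); 2 carbon monoxide
Product: 5 methyl (2E)-6-formyl-3,7-dimethyloct-2-enoate (racemic at C6), via B-alkyl-9-BBN adduct 3 (not isolated), via alpha-alkoxyalkylborane 4 (not isolated)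
Conditions: 9-BBN-H, THF, 65 °C; CO (1 atm), LiAlH(Ot-Bu)3, THF, 0 °C; H2O2, NaH2PO4/K2HPO4 buffer (pH 7), 0 °C
Reagents that add atoms: carbon monoxide [C-]#[O+]
Why: Brown hydroboration–carbonylation, in which 9-BBN-H adds only to the electron-rich 6,7-alkene with boron on the less substituted C6, CO inserts with migration of the sec-alkyl group, the hindered hydride (inert to the enoate) holds the sequence at the aldehyde level and buffered oxidation frees the formyl group; the new C6 centre is racemic, which is harmless because it becomes sp2 in step 3.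

Step 2
Reactants: 5 methyl (2E)-6-formyl-3,7-dimethyloct-2-enoate (racemic)
Product: 6 methyl 2-[(1R,3RS)-1-methyl-2-oxo-3-(propan-2-yl)cyclopentyl]acetate
Conditions: cis-2-(pentafluorophenyl)-5a,10b-dihydro-4H,6H-indeno[2,1-b][1,2,4]triazolo[4,3-d][1,4]oxazin-2-ium tetrafluoroborate (20 mol %, enantiomer chosen for the (1R) product), KN(SiMe3)2 (18 mol %), toluene, 25 °C
Reagents that add atoms: none
Why: Catalytic asymmetric intramolecular Stetter reaction, extended from unbranched aldehydes to a racemic α-branched one, in which the triazolylidene turns the formyl carbon into an acyl anion equivalent that closes ring A by 5-exo attack on the β-carbon of the (E)-enoate, and the aminoindanol wall lets both antipodes of 5 react on the Re face of C3 (catalyst control), so the quaternary centre is set as (R) while the epimerisable isopropyl-bearing centre stays a mixture.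

Step 3
Reactants: 6 methyl 2-[(1R,3RS)-1-methyl-2-oxo-3-(propan-2-yl)cyclopentyl]acetate
Product: 8 methyl 2-[(1R)-1-methyl-3-(propan-2-yl)-2-(trifluoromethylsulfonyloxy)cyclopent-2-en-1-yl]acetate, via potassium enolate 7 (not isolated)
Conditions: KN(SiMe3)2, THF, −78 to 0 °C; PhNTf2, 0 °C to rt
Reagents that add atoms: N-phenylbis(trifluoromethanesulfonimide) O=S(=O)(N(c1ccccc1)S(=O)(=O)C(F)(F)F)C(F)(F)F
Why: Enolate O-sulfonylation, regiospecific because the ketone has a single α-hydrogen (about five pKa units more acidic than the ester CH2, so proton transfer funnels to the ketone enolate), so both C3 epimers converge on one tetrasubstituted enol triflate and the quaternary centre is untouched.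

Step 4
Reactants: 8 methyl 2-[(1R)-1-methyl-3-(propan-2-yl)-2-(trifluoromethylsulfonyloxy)cyclopent-2-en-1-yl]acetate; 9 (4-ethoxy-4-oxobutyl)zinc bromide
Product: 10 ethyl 4-[(5R)-5-(2-methoxy-2-oxoethyl)-5-methyl-2-(propan-2-yl)cyclopent-1-en-1-yl]butanoate
Conditions: PdCl2(dppf) (5 mol %), LiCl, THF/NMP, 60 °C
Reagents that add atoms: (4-ethoxy-4-oxobutyl)zinc bromide CCOC(=O)CCC[Zn]Br
Why: Negishi sp2–sp3 cross-coupling, in which zerovalent palladium inserts into the C–OTf bond, the ester-tolerant primary alkylzinc transmetalates and the wide-bite-angle ligand favours reductive elimination over β-hydride loss, placing C6 on C5 with the alkene exactly where the enolate was, as in couplings of the similarly flanked 2,6,6-trimethylcyclohexenyl triflate.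

Step 5
Reactants: 10 ethyl 4-[(5R)-5-(2-methoxy-2-oxoethyl)-5-methyl-2-(propan-2-yl)cyclopent-1-en-1-yl]butanoate
Product: 11 4-[(5R)-5-methyl-5-(2-oxoethyl)-2-(propan-2-yl)cyclopent-1-en-1-yl]butanal
Conditions: i-Bu2AlH (2.2 equiv), CH2Cl2, −78 °C; MeOH, aq. potassium sodium tartrate
Reagents that add atoms: none
Why: Partial ester reduction, in which each ester stops at −78 °C as its aluminium hemiacetal and collapses to the aldehyde only on work-up, while the tetrasubstituted alkene and the stereocentre are inert.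

Step 6
Reactants: 11 4-[(5R)-5-methyl-5-(2-oxoethyl)-2-(propan-2-yl)cyclopent-1-en-1-yl]butanal
Product: 13 (8aR)-8a-methyl-3-(propan-2-yl)-1,2,4,5,8,8a-hexahydroazulene-6-carbaldehyde (daucenal), via beta-hydroxy aldehyde 12 (not isolated)
Conditions: dibenzylammonium trifluoroacetate (0.5 equiv), toluene (0.01 M), 60 °C
Reagents that add atoms: none
Why: Amine-salt-mediated intramolecular aldol condensation, in which the unhindered butanal arm forms the enamine and its α-carbon C8 attacks the C9 aldehyde (the competing nucleophile C10 is neopentyl), the ring A alkene holds both arms on the same side for seven-ring closure, and E1cB loss of water erases the transient centres of 12.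

Step 7
Reactants: 13 daucenal
Product: 14 [(8aR)-8a-methyl-3-(propan-2-yl)-1,2,4,5,8,8a-hexahydroazulen-6-yl]methanol (dauca-4,8-dien-14-ol)
Conditions: NaBH4, CeCl3·7H2O, MeOH, 0 °C
Reagents that add atoms: none
Why: Luche reduction gives clean 1,2-reduction of the enal to the primary allylic alcohol without touching either alkene or creating a stereocentre.

Step 8
Reactants: 14 dauca-4,8-dien-14-ol; 15 4-hydroxy-3-methoxybenzoic acid (vanillic acid)
Product: 16 [(8aR)-8a-methyl-3-(propan-2-yl)-1,2,4,5,8,8a-hexahydroazulen-6-yl]methyl 4-hydroxy-3-methoxybenzoate (target)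
Conditions: PPh3, DIAD, THF, 0 °C to rt
Reagents that add atoms: vanillic acid COc1cc(C(=O)O)ccc1O
Why: Mitsunobu esterification, chemoselective without phenol protection because only the carboxylic acid (pKa about 4.5, against about 9.5 for the phenol) protonates the betaine, and its carboxylate displaces the primary allylic oxyphosphonium by SN2, far from the stereocentre.

Compound list
1 | methyl (2E)-3,7-dimethylocta-2,6-dienoate (methyl geranate) | COC(=O)/C=C(\C)CCC=C(C)C | starting material
2 | carbon monoxide | [C-]#[O+] | starting material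
3 | methyl (2E)-6-(9-borabicyclo[3.3.1]nonan-9-yl)-3,7-dimethyloct-2-enoate (racemic) | COC(=O)/C=C(\C)CCC(C(C)C)B1C2CCCC1CCC2 | intermediate
4 | methyl (2E)-6-[(9-borabicyclo[3.3.1]nonan-9-yl)(hydroxy)methyl]-3,7-dimethyloct-2-enoate (present as its aluminium alkoxide, drawn as the alcohol; diastereomer mixture) | COC(=O)/C=C(\C)CCC(C(C)C)C(O)B1C2CCCC1CCC2 | intermediate
5 | methyl (2E)-6-formyl-3,7-dimethyloct-2-enoate (racemic) | COC(=O)/C=C(\C)CCC(C=O)C(C)C | intermediate
6 | methyl 2-[(1R,3RS)-1-methyl-2-oxo-3-(propan-2-yl)cyclopentyl]acetate | COC(=O)C[C@@]1(C)CCC(C(C)C)C1=O | intermediate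
7 | potassium (5R)-5-(2-methoxy-2-oxoethyl)-5-methyl-2-(propan-2-yl)cyclopent-1-en-1-olate | COC(=O)C[C@@]1(C)CCC(C(C)C)=C1[O-].[K+] | intermediate
8 | methyl 2-[(1R)-1-methyl-3-(propan-2-yl)-2-(trifluoromethylsulfonyloxy)cyclopent-2-en-1-yl]acetate | COC(=O)C[C@@]1(C)CCC(C(C)C)=C1OS(=O)(=O)C(F)(F)F | intermediate
9 | (4-ethoxy-4-oxobutyl)zinc bromide | CCOC(=O)CCC[Zn]Br | starting material
10 | ethyl 4-[(5R)-5-(2-methoxy-2-oxoethyl)-5-methyl-2-(propan-2-yl)cyclopent-1-en-1-yl]butanoate | COC(=O)C[C@@]1(C)CCC(C(C)C)=C1CCCC(=O)OCC | intermediate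
11 | 4-[(5R)-5-methyl-5-(2-oxoethyl)-2-(propan-2-yl)cyclopent-1-en-1-yl]butanal | O=CC[C@@]1(C)CCC(C(C)C)=C1CCCC=O | intermediate
12 | (8aR)-7-hydroxy-8a-methyl-3-(propan-2-yl)-1,2,4,5,6,7,8,8a-octahydroazulene-6-carbaldehyde (mixture at C6 and C7) | O=CC2C(O)C[C@@]3(C)CCC(C(C)C)=C3CC2 | intermediate
13 | (8aR)-8a-methyl-3-(propan-2-yl)-1,2,4,5,8,8a-hexahydroazulene-6-carbaldehyde (daucenal) | O=CC2=CC[C@@]3(C)CCC(C(C)C)=C3CC2 | intermediate
14 | [(8aR)-8a-methyl-3-(propan-2-yl)-1,2,4,5,8,8a-hexahydroazulen-6-yl]methanol | OCC2=CC[C@@]3(C)CCC(C(C)C)=C3CC2 | intermediate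
15 | 4-hydroxy-3-methoxybenzoic acid (vanillic acid) | COc1cc(C(=O)O)ccc1O | starting material
16 | [(8aR)-8a-methyl-3-(propan-2-yl)-1,2,4,5,8,8a-hexahydroazulen-6-yl]methyl 4-hydroxy-3-methoxybenzoate | COc1cc(C(=O)OCC2=CC[C@@]3(C)CCC(C(C)C)=C3CC2)ccc1O | target

Total step count: 8. Longest linear sequence: 8 (compounds 1 to 16; 9, 15 and the triazolium salt are purchased).

Steps most likely to fail

Step 2. The α-branched aldehyde may engage the carbene too slowly, or one antipode of 5 may be mismatched and lower the ee.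
The fallback sets out from 1 and returns at 6. It installs the isopropyl group after ring closure, so the cyclisation runs on the unbranched aldehyde class for which quaternary-centre formation is established.
- Selective ozonolysis of the electron-rich 6,7-alkene of 1 (1 equiv O3, CH2Cl2, −78 °C; Me2S) gives methyl (2E)-3-methyl-6-oxohex-2-enoate F1.
- Wittig homologation with (methoxymethylidene)triphenylphosphorane F2 (from the phosphonium chloride and KOt-Bu) gives methyl (2E)-7-methoxy-3-methylhepta-2,6-dienoate F3.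
- Aqueous HCl in THF then gives methyl (2E)-3-methyl-7-oxohept-2-enoate F4.
- The (5aR,10bS) triazolium salt and the same base cyclise this to methyl 2-[(1R)-1-methyl-2-oxocyclopentyl]acetate F5.
- Its zinc enolate (LiN(i-Pr)2, ZnCl2, −78 °C) adds to acetone to give methyl 2-[(1R)-3-(2-hydroxypropan-2-yl)-1-methyl-2-oxocyclopentyl]acetate F6.
- p-TsOH in hot benzene dehydrates this to methyl 2-[(1R)-1-methyl-2-oxo-3-(propan-2-ylidene)cyclopentyl]acetate F7.
- Hydrogenation (H2, Pd/C) delivers 6.

Step 6. Seven-ring aldol closure may oligomerise, or C10 may act as the nucleophile and give the regioisomeric enal.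
The fallback sets out from 10 and returns at 14, bypassing steps 5 to 7. It closes ring B at the ester oxidation level under reversible, thermodynamic control.
- Dieckmann condensation (KOt-Bu, toluene) gives the less hindered β-keto ester ethyl (8aR)-8a-methyl-7-oxo-3-(propan-2-yl)-1,2,4,5,6,7,8,8a-octahydroazulene-6-carboxylate F8.
- NaBH4 gives ethyl (8aR)-7-hydroxy-8a-methyl-3-(propan-2-yl)-1,2,4,5,6,7,8,8a-octahydroazulene-6-carboxylate F9.
- MsCl and Et3N give ethyl (8aR)-8a-methyl-7-(methylsulfonyloxy)-3-(propan-2-yl)-1,2,4,5,6,7,8,8a-octahydroazulene-6-carboxylate F10.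
- DBU eliminates towards the acidic C8–H to give ethyl (8aR)-8a-methyl-3-(propan-2-yl)-1,2,4,5,8,8a-hexahydroazulene-6-carboxylate F11.
- i-Bu2AlH (2.2 equiv) reduces this directly to 14.

Step 1. Carbonylative migration of the hindered sec-alkyl group on boron may be sluggish.
The fallback sets out from 1 and returns at 5. It brings in the extra carbon as an electrophile instead.
- The Me2AlCl-promoted ene reaction of 1 with paraformaldehyde (CH2Cl2, 0 °C) bonds C6 to CH2O and gives methyl (2E)-6-(hydroxymethyl)-3,7-dimethylocta-2,7-dienoate F12.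
- RhCl(PPh3)3 and H2 saturate only the 1,1-disubstituted alkene to give methyl (2E)-6-(hydroxymethyl)-3,7-dimethyloct-2-enoate F13.
- Dess–Martin oxidation gives 5.

Further compounds
F1 | step 2 | methyl (2E)-3-methyl-6-oxohex-2-enoate | COC(=O)/C=C(\C)CCC=O
F2 | step 2 | (methoxymethylidene)triphenylphosphorane | COC=P(c1ccccc1)(c1ccccc1)c1ccccc1
F3 | step 2 | methyl (2E)-7-methoxy-3-methylhepta-2,6-dienoate (mixture at the 6,7-alkene) | COC(=O)/C=C(\C)CCC=COC
F4 | step 2 | methyl (2E)-3-methyl-7-oxohept-2-enoate | COC(=O)/C=C(\C)CCCC=O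
F5 | step 2 | methyl 2-[(1R)-1-methyl-2-oxocyclopentyl]acetate | COC(=O)C[C@@]1(C)CCCC1=O
F6 | step 2 | methyl 2-[(1R)-3-(2-hydroxypropan-2-yl)-1-methyl-2-oxocyclopentyl]acetate (mixture at C3) | COC(=O)C[C@@]1(C)CCC(C(C)(C)O)C1=O
F7 | step 2 | methyl 2-[(1R)-1-methyl-2-oxo-3-(propan-2-ylidene)cyclopentyl]acetate | COC(=O)C[C@@]1(C)CCC(=C(C)C)C1=O
F8 | step 6 | ethyl (8aR)-8a-methyl-7-oxo-3-(propan-2-yl)-1,2,4,5,6,7,8,8a-octahydroazulene-6-carboxylate | CCOC(=O)C2C(=O)C[C@@]3(C)CCC(C(C)C)=C3CC2
F9 | step 6 | ethyl (8aR)-7-hydroxy-8a-methyl-3-(propan-2-yl)-1,2,4,5,6,7,8,8a-octahydroazulene-6-carboxylate | CCOC(=O)C2C(O)C[C@@]3(C)CCC(C(C)C)=C3CC2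
F10 | step 6 | ethyl (8aR)-8a-methyl-7-(methylsulfonyloxy)-3-(propan-2-yl)-1,2,4,5,6,7,8,8a-octahydroazulene-6-carboxylate | CCOC(=O)C2C(OS(C)(=O)=O)C[C@@]3(C)CCC(C(C)C)=C3CC2
F11 | step 6 | ethyl (8aR)-8a-methyl-3-(propan-2-yl)-1,2,4,5,8,8a-hexahydroazulene-6-carboxylate | CCOC(=O)C2=CC[C@@]3(C)CCC(C(C)C)=C3CC2
F12 | step 1 | methyl (2E)-6-(hydroxymethyl)-3,7-dimethylocta-2,7-dienoate (racemic) | COC(=O)/C=C(\C)CCC(CO)C(C)=C
F13 | step 1 | methyl (2E)-6-(hydroxymethyl)-3,7-dimethyloct-2-enoate (racemic) | COC(=O)/C=C(\C)CCC(CO)C(C)C
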